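**Assumptions:** The target (5-hydroxy-7-methoxy-6,8-dimethyl-3',4'-dihydroxy-5'-prenylflavone) has no stereocentres and its prenyl alkene has no E/Z isomerism, so no stereocontrol is needed. Methyl 3-bromo-4,5-dihydroxybenzoate is taken as a catalogue compound. The route is designed from known reaction types and has not been run.

## Retrosynthetic overview

1. The pyranone C ring is formed last, by acid cyclodehydration of a 1,3-diketone; the same acid removes the two MOM groups.
2. The diketone comes from a Claisen condensation of a C2-symmetric 2,6-dihydroxyacetophenone polyanion (A ring) with a methyl benzoate (B ring). Symmetry means only one flavone regioisomer can form.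
3. A ring: phloroacetophenone, double C-methylation, then selective 4-O-methylation.
4. B ring: methyl 3-bromo-4,5-dihydroxybenzoate, bis-MOM protection, then Stille prenylation at the C–Br bond.

## Route

**Step 1**
Reactants: 1, 2',4',6'-trihydroxyacetophenone
Product: 2, 1-(2,4,6-trihydroxy-3,5-dimethylphenyl)ethan-1-one
Conditions: NaOMe (3.5 equiv), MeI (2.3 equiv), MeOH, 0 °C → reflux
Reagents that add atoms: iodomethane, CI (two CH3)
Why: Phloroglucinol-type C-alkylation: in protic solvent the acylphloroglucinol anion reacts as its keto tautomer at ring carbon, and stoichiometry limits it to the two free positions; the gem-dimethyl over-alkylation by-product is removed by chromatography.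

**Step 2**
Reactants: 2, 1-(2,4,6-trihydroxy-3,5-dimethylphenyl)ethan-1-one
Product: 3, 1-(2,6-dihydroxy-4-methoxy-3,5-dimethylphenyl)ethan-1-one
Conditions: Me2SO4 (1.05 equiv), K2CO3 (1.1 equiv), acetone, rt → 40 °C
Reagents that add atoms: dimethyl sulfate, COS(=O)(=O)OC (one CH3)
Why: Selective Williamson O-methylation: the para OH is the most acidic and is not hydrogen-bonded to the ketone, so it reacts first with one equivalent of base and electrophile.

**Step 3**
Reactants: 4, methyl 3-bromo-4,5-dihydroxybenzoate
Product: 5, methyl 3-bromo-4,5-bis(methoxymethoxy)benzoate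
Conditions: MOMCl (3 equiv), i-Pr2NEt, CH2Cl2, 0 °C → rt
Reagents that add atoms: chloromethyl methyl ether, COCCl (two CH2OCH3)
Why: Standard acetal protection of both catechol OH groups; MOM survives Pd coupling and strong base and is removed in the final acid step.

**Step 4**
Reactants: 5, methyl 3-bromo-4,5-bis(methoxymethoxy)benzoate
Product: 6, methyl 3,4-bis(methoxymethoxy)-5-(3-methylbut-2-en-1-yl)benzoate
Conditions: prenyl-SnBu3 (1.5 equiv), Pd(PPh3)4 (5 mol%), DMF (degassed), 100 °C; aq. KF work-up
Reagents that add atoms: tributyl(3-methylbut-2-en-1-yl)stannane, CCCC[Sn](CCCC)(CCCC)CC=C(C)C (prenyl group)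
Why: Stille coupling of the aryl bromide with the prenylstannane gives the linear prenyl arene under neutral conditions that leave the ester and MOM ethers untouched.

**Step 5**
Reactants: 3, 1-(2,6-dihydroxy-4-methoxy-3,5-dimethylphenyl)ethan-1-one; 6, methyl 3,4-bis(methoxymethoxy)-5-(3-methylbut-2-en-1-yl)benzoate
Product: 7, 1-[3,4-bis(methoxymethoxy)-5-(3-methylbut-2-en-1-yl)phenyl]-3-(2,6-dihydroxy-4-methoxy-3,5-dimethylphenyl)propane-1,3-dione (isolated as an enol/cyclic hemiketal mixture, used crude)
Conditions: 3, LiHMDS (4.5 equiv), THF, −78 → −10 °C; then 6, −78 °C → rt (warm to 50 °C if slow); aq. NH4Cl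
Reagents that add atoms: none (MeOH is lost)
Why: Crossed Claisen condensation of the lithium polyanion (two phenoxides plus enolate) with a non-enolisable ester, driven by formation of the stabilised diketonate; any O-acylation funnels to the same diketone by Baker–Venkataraman rearrangement, so the A-ring phenols need no protection.

**Step 6**
Reactants: 7, the 1,3-diketone
Product: 8, Muxiangrine III, 2-[3,4-dihydroxy-5-(3-methylbut-2-en-1-yl)phenyl]-5-hydroxy-7-methoxy-6,8-dimethyl-4H-chromen-4-one
Conditions: 3 M aq. HCl/MeOH (1:5), 50 °C, 1–2 h, monitored closely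
Reagents that add atoms: none
Why: Acid-catalysed cyclodehydration of the o-hydroxyaryl diketone closes the γ-pyrone, and the same acid methanolyses both MOM acetals. Either ortho OH gives the same flavone, the other becomes the chelated 5-OH, and the aryl methyl ether is stable.

## Compound list

1 | 2',4',6'-trihydroxyacetophenone | CC(=O)c1c(O)cc(O)cc1O | starting material
2 | 1-(2,4,6-trihydroxy-3,5-dimethylphenyl)ethan-1-one | CC(=O)c1c(O)c(C)c(O)c(C)c1O | intermediate
3 | 1-(2,6-dihydroxy-4-methoxy-3,5-dimethylphenyl)ethan-1-one | CC(=O)c1c(O)c(C)c(OC)c(C)c1O | intermediate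
4 | methyl 3-bromo-4,5-dihydroxybenzoate | COC(=O)c1cc(O)c(O)c(Br)c1 | starting material
5 | methyl 3-bromo-4,5-bis(methoxymethoxy)benzoate | COC(=O)c1cc(OCOC)c(OCOC)c(Br)c1 | intermediate
6 | methyl 3,4-bis(methoxymethoxy)-5-(3-methylbut-2-en-1-yl)benzoate | COC(=O)c1cc(OCOC)c(OCOC)c(CC=C(C)C)c1 | intermediate
7 | 1-[3,4-bis(methoxymethoxy)-5-(3-methylbut-2-en-1-yl)phenyl]-3-(2,6-dihydroxy-4-methoxy-3,5-dimethylphenyl)propane-1,3-dione | COc1c(C)c(O)c(C(=O)CC(=O)c2cc(OCOC)c(OCOC)c(CC=C(C)C)c2)c(O)c1C | intermediate
8 | Muxiangrine III | COc1c(C)c(O)c2c(=O)cc(-c3cc(O)c(O)c(CC=C(C)C)c3)oc2c1C | target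

## Summary

Total steps: 6. Longest linear sequence: 4 (steps 1, 2, 5, 6 or steps 3, 4, 5, 6).

Steps most likely to fail, each with a fallback that changes the approach:

1. **Step 5 (polyanion Claisen with an electron-rich methyl benzoate may be sluggish).** Fallback: switch to a chalcone route. Use the aldehyde analogue of 6 (from 3-bromo-4,5-dihydroxybenzaldehyde by the same MOM/Stille sequence), mono-MOM-protect 3, run a Claisen–Schmidt aldol (KOH/EtOH) to the 2'-hydroxychalcone, oxidatively cyclise with catalytic I2/DMSO, then remove MOM.
2. **Step 6 (acid may cyclise the prenyl group onto the freed 4'-OH to give a 2,2-dimethylchroman, or add HCl/MeOH across the alkene).** Fallback: install the prenyl group last. Carry bromide 5 instead of 6 through steps 5–6 to the 3'-bromo-4',5'-dihydroxyflavone, peracetylate, Stille-prenylate, and deacetylate with K2CO3/MeOH, so the prenyl group never meets acid.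
3. **Step 1 (C-methylation gives mono-, di- and gem-dimethyl mixtures and a modest yield).** Fallback: start from commercial 2',6'-dihydroxy-4'-methoxyacetophenone, bis-aminomethylate C3/C5 (Mannich, CH2O/secondary amine), and reductively cleave the benzylic amines to methyl groups. This gives 3 directly and also bypasses step 2.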